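**Retrosynthetic overview**
- The oxirane is formed last, by face-selective epoxidation of the C1=C10 enal of a ten-membered enal diacetate.
- The enal diacetate comes from a macrocyclic 6,8-diol carrying C14 as a Weinreb amide and C7 as isopropenyl (hydrogenation, acetylation, amide reduction).
- The ten-membered ring is closed at C6–C7 by a Lewis-acid carbonyl-ene (Prins-type) reaction of an acyclic (2Z)-farnesane-type enal onto its distal isopropylidene olefin. This is the 1,10-closure of farnesyl diphosphate to the germacradienyl cation, with the C6 aldehyde in place of the allyl cation; C6 and C7 are set under control of C8.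
- The acyclic chain comes from cross-metathesis of a neryl acetate-derived terminal olefin with an (R)-α-methylene-γ-butyrolactone made from prenal and ethyl 2-(bromomethyl)acrylate.
- Ring order: ten-membered carbocycle first, oxirane second.

Numbering: ring compounds use germacrane numbering (ring C1–C10; C1 is the oxirane CH, C4 bears methyl C15, C7 bears the isopropyl group C11–C13, C10 bears C14).

Assumption: in steps 3 and 12 the catalyst enantiomer written is taken to give the drawn configuration; if the sense of induction is opposite, the mirror-image ligand (step 3) or 9-amino(9-deoxy)epiquinine (step 12) is used.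

**Step 1**
Reactants: 1 neryl acetate, (2Z)-3,7-dimethylocta-2,6-dien-1-yl acetate
Product: 3 (2Z)-3-methyl-6-oxohex-2-en-1-yl acetate, via epoxide 2 (not isolated)
Conditions: mCPBA (1.05 equiv), CH2Cl2, 0 °C; then H5IO6 (1.2 equiv), THF/H2O, 0 °C
Reagents that add atoms: mCPBA, O=C(OO)c1cccc(Cl)c1
Why: The electron-rich 6,7-olefin is epoxidised (Prilezhaev) much faster than the 2,3-olefin deactivated by the allylic acetate, and periodic acid then cleaves the epoxide through its diol (Malaprade-type cleavage) to the aldehyde and acetone; no stereocentre is formed and the 2Z geometry is untouched.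

**Step 2**
Reactants: 3 (2Z)-3-methyl-6-oxohex-2-en-1-yl acetate
Product: 4 (2Z)-3-methylhepta-2,6-dien-1-yl acetate
Conditions: Ph3PCH3Br, KOtBu, THF, −78 → 0 °C
Reagents that add atoms: methyltriphenylphosphonium bromide, C[P+](c1ccccc1)(c1ccccc1)c1ccccc1.[Br-]
Why: Wittig methylenation of the aldehyde by the non-stabilised ylide is fast at low temperature and leaves the allylic acetate and the Z olefin alone; no stereocentre is formed.

**Step 3**
Reactants: 5 prenal (3-methylbut-2-enal); 6 ethyl 2-(bromomethyl)acrylate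
Product: 9 (5R)-3-methylidene-5-(2-methylprop-1-en-1-yl)oxolan-2-one, via silyl ether 7 (not isolated), via hydroxy ester 8 (not isolated)
Conditions: CrCl2 (10 mol %), (R,R)-1,8-bis(4-isopropyl-4,5-dihydrooxazol-2-yl)-3,6-diphenyl-9H-carbazole (11 mol %), iPr2NEt, Mn powder (2 equiv), TMSCl (1.5 equiv), THF, rt; then 1 M HCl, THF; TsOH·H2O (cat.), CH2Cl2, rt
Reagents that add atoms: none
Why: Catalytic asymmetric Nozaki–Hiyama–Kishi 2-(alkoxycarbonyl)allylation: the allylchromium species from 6 adds 1,2 to the enal inside the chiral carbazole-bis(oxazoline) complex, which sets C8 as R; Mn and TMSCl turn the catalyst over, and acid removes the silyl group and closes the γ-lactone.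

**Step 4**
Reactants: 4 (2Z)-3-methylhepta-2,6-dien-1-yl acetate (2 equiv); 9 (5R)-3-methylidene-5-(2-methylprop-1-en-1-yl)oxolan-2-one
Product: 10 (2Z)-3-methyl-6-[(3E,5R)-5-(2-methylprop-1-en-1-yl)-2-oxooxolan-3-ylidene]hex-2-en-1-yl acetate
Conditions: second-generation Hoveyda–Grubbs catalyst RuCl2(H2IMes)(=CH-C6H4-2-OiPr) (5 mol %), 2,6-dichloro-1,4-benzoquinone (10 mol %), CH2Cl2, 40 °C
Reagents that add atoms: none
Why: Olefin cross-metathesis between the terminal olefin of 4 and the 1,1-disubstituted enoate olefin of 9 gives the thermodynamically preferred E-alkylidene lactone (C2 cis to C9, trans to the carbonyl); the trisubstituted olefins of both partners are too hindered to react, the benzoquinone suppresses olefin migration, and C8 is untouched.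

**Step 5**
Reactants: 10 (2Z)-3-methyl-6-[(3E,5R)-5-(2-methylprop-1-en-1-yl)-2-oxooxolan-3-ylidene]hex-2-en-1-yl acetate
Product: 11 (2E,6Z)-8-hydroxy-2-[(2R)-2-hydroxy-4-methylpent-3-en-1-yl]-N-methoxy-N,6-dimethylocta-2,6-dienamide
Conditions: MeNH(OMe)·HCl (6 equiv), iPrMgCl (12 equiv), THF, −20 → 0 °C
Reagents that add atoms: N,O-dimethylhydroxylamine hydrochloride, CNOC.Cl
Why: Aminolysis by the chloromagnesium amide (Weinreb amide formation) opens the lactone at the acyl–oxygen bond, so C8 keeps its configuration, and the same reagent removes the acetate as N-methoxy-N-methylacetamide; C14 stays at the acid oxidation level while the C6 alcohol is freed.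

**Step 6**
Reactants: 11 (2E,6Z)-8-hydroxy-2-[(2R)-2-hydroxy-4-methylpent-3-en-1-yl]-N-methoxy-N,6-dimethylocta-2,6-dienamide
Product: 12 (2E,6Z)-2-[(2R)-2-hydroxy-4-methylpent-3-en-1-yl]-N-methoxy-N,6-dimethyl-8-oxoocta-2,6-dienamide
Conditions: TEMPO (10 mol %), PhI(OAc)2 (1.1 equiv), CH2Cl2, 0 °C → rt
Reagents that add atoms: none
Why: Oxoammonium (TEMPO) oxidation converts the primary allylic alcohol to the aldehyde much faster than the secondary allylic alcohol and does not isomerise the neral-type Z-enal.

**Step 7**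
Reactants: 12 (2E,6Z)-2-[(2R)-2-hydroxy-4-methylpent-3-en-1-yl]-N-methoxy-N,6-dimethyl-8-oxoocta-2,6-dienamide
Product: 13 (2E,6Z)-N-methoxy-N,6-dimethyl-2-[(2R)-4-methyl-2-(triethylsilyloxy)pent-3-en-1-yl]-8-oxoocta-2,6-dienamide
Conditions: TESCl, imidazole, CH2Cl2, 0 °C
Reagents that add atoms: chlorotriethylsilane, CC[Si](Cl)(CC)CC
Why: Silyl ether formation at the C8 alcohol blocks chelation to aluminium, makes the oxygen face of the 7,11-olefin the hindered one, and the group falls off in the acidic work-up of step 8.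

**Step 8**
Reactants: 13 (2E,6Z)-N-methoxy-N,6-dimethyl-2-[(2R)-4-methyl-2-(triethylsilyloxy)pent-3-en-1-yl]-8-oxoocta-2,6-dienamide
Product: 15 (1(10)E,4Z,6S,7S,8R)-6,8-dihydroxy-N-methoxy-N-methylgermacra-1(10),4,11-trien-14-amide, via silyl ether 14 (not isolated)
Conditions: Me2AlCl (4 equiv), CH2Cl2, 13 added over 10 h to 0.002 M, −78 → −30 °C; then 1 M HCl, THF/MeOH, 0 °C
Reagents that add atoms: none
Why: Proposed new method: a Lewis-acid (Prins-type) carbonyl-ene macrocyclisation in which the Me2AlCl-complexed C6 aldehyde takes the role of the allyl cation of farnesyl diphosphate and is attacked at C7 by the distal trisubstituted 7,11-olefin (Markovnikov, tertiary C11 cation character), a methyl hydrogen passing to oxygen through the six-centre ene array to leave the isopropenyl group; the 1(10) and 4,5 olefins are conjugated to carbonyl groups and so are not nucleophilic, attack on C1 would be a disfavoured 5-endo closure, the two cis olefins pre-fold the chain and high dilution suppresses oligomers; A(1,3) strain with the cis methyl on C11 holds H8 in the olefin plane, so the aldehyde, tethered through C9, adds to the C7 face anti to the bulky OSiEt3 group (7,8-syn), and the aluminium-bound oxygen sits anti to C8 with H6 between C8 and C11 (6,7-syn), which gives 6S,7S in 15 after acid removal of the silyl group; the closest known chemistry is the Me2AlCl-promoted intramolecular carbonyl-ene reaction that closes six- and seven-membered rings and the Lewis-acid ene macrocyclisations that close 14- to 16-membered rings.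

**Step 9**
Reactants: 15 (1(10)E,4Z,6S,7S,8R)-6,8-dihydroxy-N-methoxy-N-methylgermacra-1(10),4,11-trien-14-amide
Product: 16 (1(10)E,4Z,6S,7S,8R)-6,8-dihydroxy-N-methoxy-N-methylgermacra-1(10),4-dien-14-amide
Conditions: H2 (1 atm), RhCl(PPh3)3 (10 mol %), benzene/EtOH, rt
Reagents that add atoms: none
Why: Homogeneous hydrogenation with RhCl(PPh3)3 reduces only the 1,1-disubstituted isopropenyl olefin; the two trisubstituted ring olefins (one conjugated to the amide) are too hindered to bind rhodium, and no stereocentre changes.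

**Step 10**
Reactants: 16 (1(10)E,4Z,6S,7S,8R)-6,8-dihydroxy-N-methoxy-N-methylgermacra-1(10),4-dien-14-amide
Product: 17 (1(10)E,4Z,6S,7S,8R)-6,8-diacetoxy-N-methoxy-N-methylgermacra-1(10),4-dien-14-amide
Conditions: Ac2O, pyridine, DMAP (cat.), CH2Cl2, rt
Reagents that add atoms: acetic anhydride, CC(=O)OC(C)=O
Why: DMAP-catalysed acylation esterifies both secondary alcohols; only O–H bonds react, so C6 and C8 keep their configuration.

**Step 11**
Reactants: 17 (1(10)E,4Z,6S,7S,8R)-6,8-diacetoxy-N-methoxy-N-methylgermacra-1(10),4-dien-14-amide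
Product: 18 (1(10)E,4Z,6S,7S,8R)-6,8-diacetoxygermacra-1(10),4-dien-14-al
Conditions: Cp2Zr(H)Cl (1.5 equiv), THF, rt, 20 min
Reagents that add atoms: none
Why: Hydrozirconation of the amide carbonyl with Cp2Zr(H)Cl gives a stable zirconated hemiaminal that releases the aldehyde on work-up; this amide-to-aldehyde reduction tolerates esters and hindered olefins, so both acetates and both ring olefins survive and the E-enal is obtained without over-reduction.

**Step 12**
Reactants: 18 (1(10)E,4Z,6S,7S,8R)-6,8-diacetoxygermacra-1(10),4-dien-14-al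
Product: 19 (1R,4Z,6S,7S,8R,10S)-6,8-diacetoxy-1,10-epoxygermacr-4-en-14-al
Conditions: 9-amino(9-deoxy)epiquinidine (10 mol %), TFA (20 mol %), 50% aq. H2O2 (3 equiv), dioxane, 35 °C
Reagents that add atoms: hydrogen peroxide, OO
Why: Amine-catalysed Weitz–Scheffer epoxidation: the primary amine forms the iminium ion of the α-branched enal, H2O2 adds to C1 and the resulting enamine closes the oxirane on the face left open by the catalyst; the ring keeps C2 and C9 cis, which gives the (1R,10S) cis-epoxide, and neither the acetates nor the unactivated 4,5-olefin react with H2O2.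

**Compound list**
1 | neryl acetate, (2Z)-3,7-dimethylocta-2,6-dien-1-yl acetate | CC(=O)OC/C=C(/C)CCC=C(C)C | starting material
2 | (2Z)-5-(3,3-dimethyloxiran-2-yl)-3-methylpent-2-en-1-yl acetate (racemic at the oxirane) | CC(=O)OC/C=C(/C)CCC1OC1(C)C | intermediate (not isolated)
3 | (2Z)-3-methyl-6-oxohex-2-en-1-yl acetate | CC(=O)OC/C=C(/C)CCC=O | intermediate
4 | (2Z)-3-methylhepta-2,6-dien-1-yl acetate | CC(=O)OC/C=C(/C)CCC=C | intermediate
5 | prenal, 3-methylbut-2-enal | CC(C)=CC=O | starting material
6 | ethyl 2-(bromomethyl)acrylate | C=C(CBr)C(=O)OCC | starting material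
7 | ethyl (4R)-6-methyl-2-methylidene-4-(trimethylsilyloxy)hept-5-enoate | C=C(C[C@@H](O[Si](C)(C)C)C=C(C)C)C(=O)OCC | intermediate (not isolated)
8 | ethyl (4R)-4-hydroxy-6-methyl-2-methylidenehept-5-enoate | C=C(C[C@@H](O)C=C(C)C)C(=O)OCC | intermediate (not isolated)
9 | (5R)-3-methylidene-5-(2-methylprop-1-en-1-yl)oxolan-2-one | C=C1C[C@@H](OC1=O)C=C(C)C | intermediate
10 | (2Z)-3-methyl-6-[(3E,5R)-5-(2-methylprop-1-en-1-yl)-2-oxooxolan-3-ylidene]hex-2-en-1-yl acetate | CC(=O)OC/C=C(/C)CC/C=C1\C[C@@H](OC1=O)C=C(C)C | intermediate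
11 | (2E,6Z)-8-hydroxy-2-[(2R)-2-hydroxy-4-methylpent-3-en-1-yl]-N-methoxy-N,6-dimethylocta-2,6-dienamide | OC/C=C(/C)CC/C=C(\C[C@@H](O)C=C(C)C)C(=O)N(C)OC | intermediate
12 | (2E,6Z)-2-[(2R)-2-hydroxy-4-methylpent-3-en-1-yl]-N-methoxy-N,6-dimethyl-8-oxoocta-2,6-dienamide | O=C/C=C(/C)CC/C=C(\C[C@@H](O)C=C(C)C)C(=O)N(C)OC | intermediate
13 | (2E,6Z)-N-methoxy-N,6-dimethyl-2-[(2R)-4-methyl-2-(triethylsilyloxy)pent-3-en-1-yl]-8-oxoocta-2,6-dienamide | O=C/C=C(/C)CC/C=C(\C[C@@H](O[Si](CC)(CC)CC)C=C(C)C)C(=O)N(C)OC | intermediate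
14 | (1(10)E,4Z,6S,7R,8R)-6-hydroxy-N-methoxy-N-methyl-8-(triethylsilyloxy)germacra-1(10),4,11-trien-14-amide (ten-membered ring, both ring olefins ring-cis, isopropenyl on C7; 7R only because the silyl group changes the priorities) | O[C@H]1/C=C(/C)CC/C=C(/C(=O)N(C)OC)C[C@@H](O[Si](CC)(CC)CC)[C@@H]1C(C)=C | intermediate (not isolated)
15 | (1(10)E,4Z,6S,7S,8R)-6,8-dihydroxy-N-methoxy-N-methylgermacra-1(10),4,11-trien-14-amide | O[C@H]1/C=C(/C)CC/C=C(/C(=O)N(C)OC)C[C@@H](O)[C@@H]1C(C)=C | intermediate
16 | (1(10)E,4Z,6S,7S,8R)-6,8-dihydroxy-N-methoxy-N-methylgermacra-1(10),4-dien-14-amide | O[C@H]1/C=C(/C)CC/C=C(/C(=O)N(C)OC)C[C@@H](O)[C@@H]1C(C)C | intermediate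
17 | (1(10)E,4Z,6S,7S,8R)-6,8-diacetoxy-N-methoxy-N-methylgermacra-1(10),4-dien-14-amide | CC(=O)O[C@H]1/C=C(/C)CC/C=C(/C(=O)N(C)OC)C[C@@H](OC(C)=O)[C@@H]1C(C)C | intermediate
18 | (1(10)E,4Z,6S,7S,8R)-6,8-diacetoxygermacra-1(10),4-dien-14-al | CC(=O)O[C@H]1/C=C(/C)CC/C=C(/C=O)C[C@@H](OC(C)=O)[C@@H]1C(C)C | intermediate
19 | (1R,4Z,6S,7S,8R,10S)-6,8-diacetoxy-1,10-epoxygermacr-4-en-14-al | CC(=O)O[C@H]1/C=C(/C)CC[C@H]2O[C@@]2(C=O)C[C@@H](OC(C)=O)[C@@H]1C(C)C | target

**Step count**
Total steps: 12. Longest linear sequence: 11 steps (1 → 3 → 4 → 10 → 11 → 12 → 13 → 15 → 16 → 17 → 18 → 19); step 3 is the convergent branch.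

**Steps most likely to fail**

Step 8 (ene macrocyclisation). The risks are oligomerisation, ionisation of the allylic silyl ether, Z→E isomerisation of the complexed enal, and attack on the wrong olefin face; the facial prediction rests on a qualitative model. Fallback: the fallback sets out from 13 and replaces the Lewis-acid closure by an allylmetal addition. Ene-type chlorination of the isopropylidene group (NCS, PhSeCl cat., CH2Cl2) gives the transposed allylic chloride F1. CrCl2 in THF at high dilution turns it into an allylchromium species that adds through its γ-carbon (C7) to the C6 aldehyde in a closed chair transition state (intramolecular Nozaki–Hiyama allylation). Its anti preference corresponds to the required C6/C7 relationship. Aqueous work-up returns the route at 14, which is desilylated to 15 as in step 8.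

Step 12 (amine-catalysed epoxidation). The hindered macrocyclic enal may form the iminium ion slowly, and catalyst and ring may disagree on the face. Fallback: the fallback sets out from 18 and uses a hydroxyl-directed titanium epoxidation. Luche reduction (NaBH4, CeCl3·7H2O, MeOH, −40 °C) gives the allylic alcohol F2. Sharpless epoxidation (Ti(OiPr)4, D-(−)-diethyl tartrate, tBuOOH, 4 Å sieves, CH2Cl2, −20 °C) gives the epoxy alcohol F3; the D-(−) tartrate is chosen because the required oxirane belongs to the (2R,3R) series that this tartrate gives with E-allylic alcohols. Dess–Martin oxidation (NaHCO3, CH2Cl2) then comes back to the route at 19.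

Step 3 (asymmetric chromium allylation). A β,β-disubstituted enal with an electron-poor allyl bromide may give low enantioselectivity. Fallback: the fallback sets out from 5 and 6 and sets C8 by ketone reduction. Zinc-mediated Barbier allylation (Zn, THF/aq. NH4Cl) gives the racemic hydroxy ester F4. Dess–Martin oxidation gives the dienone ester F5. Corey–Bakshi–Shibata reduction ((S)-2-methyl-CBS-oxazaborolidine, catecholborane, toluene, −78 °C; isobutenyl as the large group) gives the (R)-alcohol and comes back to the route at 8, which is lactonised with TsOH to 9.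

**Further compounds**
F1 | step 8 | (2E,6Z)-2-[(2R)-3-chloro-4-methyl-2-(triethylsilyloxy)pent-4-en-1-yl]-N-methoxy-N,6-dimethyl-8-oxoocta-2,6-dienamide (both epimers at the C–Cl carbon) | O=C/C=C(/C)CC/C=C(\C[C@@H](O[Si](CC)(CC)CC)C(Cl)C(C)=C)C(=O)N(C)OC
F2 | step 12 | (1(10)E,4Z,6S,7S,8R)-6,8-diacetoxygermacra-1(10),4-dien-14-ol | CC(=O)O[C@H]1/C=C(/C)CC/C=C(/CO)C[C@@H](OC(C)=O)[C@@H]1C(C)C
F3 | step 12 | (1R,4Z,6S,7S,8R,10R)-6,8-diacetoxy-1,10-epoxygermacr-4-en-14-ol | CC(=O)O[C@H]1/C=C(/C)CC[C@H]2O[C@@]2(CO)C[C@@H](OC(C)=O)[C@@H]1C(C)C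
F4 | step 3 | ethyl 4-hydroxy-6-methyl-2-methylidenehept-5-enoate (racemic) | C=C(CC(O)C=C(C)C)C(=O)OCC
F5 | step 3 | ethyl 6-methyl-2-methylidene-4-oxohept-5-enoate | C=C(CC(=O)C=C(C)C)C(=O)OCC
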